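**Retrosynthetic overview**
- C7–C8: anti-selective lithium aldol between the α′-enolate of a 2-iodo-4-silyloxy-4-octenylcyclopentenone and methyl (Z)-7-oxohept-5-enoate sets C7 and C8; acetylation and desilylation finish.
- C10–I: α-iodination of the 4-silyloxy-4-[(Z)-octenyl]cyclopentenone.
- C12 carbinol: 1,2-addition of a 2-octynylzinc to (R)-4-TBSO-cyclopentenone anti to OTBS, Lindlar reduction, then desilylation/oxidation (1,3-transposition of chirality).
- Z-enal: Z-selective cross-metathesis of methyl hex-5-enoate with (Z)-butenediol, then oxidation.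
- Rings: no ring is built; the single cyclopentenone ring comes intact from the chiral building block.

Assumption: (R)-4-(TBSO)cyclopent-2-enone, 1-bromooct-2-yne, methyl hex-5-enoate, (Z)-but-2-ene-1,4-diol and a Z-selective Ru metathesis catalyst are taken as commercially available. Prostanoid numbering (C7, C8, C12) is used for the stereocentres; the target is 7S,8R,12S.

**Step 1**
Reactants: 1, (R)-4-[(tert-butyldimethylsilyl)oxy]cyclopent-2-en-1-one; 2, 1-bromooct-2-yne
Product: 3, (1S,4R)-4-[(tert-butyldimethylsilyl)oxy]-1-(oct-2-yn-1-yl)cyclopent-2-en-1-ol (OH cis to OTBS)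
Conditions: activated Zn dust, THF, 0 °C (forms the organozinc from 2); then 1, −78 → 0 °C; aq. NH4Cl
Reagents that add atoms: 1-bromooct-2-yne (compound 2), CCCCCC#CCBr
Why: Barbier-type propargylation; the allenylzinc adds SE2′ through its CH2 terminus in a 1,2-fashion to give the homopropargylic tertiary alcohol, attacking the carbonyl face anti to the C4 OTBS group, which sets the future C12 centre.

**Step 2**
Reactants: 3
Product: 4, (1S,4R)-4-[(tert-butyldimethylsilyl)oxy]-1-[(Z)-oct-2-en-1-yl]cyclopent-2-en-1-ol
Conditions: H2 (1 atm), Lindlar catalyst, quinoline, EtOAc, rt, stop at 1 equiv H2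
Reagents that add atoms: none (H2 adds only hydrogen)
Why: Lindlar semihydrogenation delivers H2 syn to the alkyne to give the Z-olefin; the ring alkene is not reduced on the poisoned catalyst.

**Step 3**
Reactants: 4
Product: 5, (1S,4R)-1-[(Z)-oct-2-en-1-yl]cyclopent-2-ene-1,4-diol (cis-diol)
Conditions: TBAF, THF, 0 °C → rt
Reagents that add atoms: none
Why: Fluoride-mediated desilylation; no other fluoride- or base-sensitive group is present.

**Step 4**
Reactants: 5
Product: 6, (S)-4-hydroxy-4-[(Z)-oct-2-en-1-yl]cyclopent-2-en-1-one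
Conditions: activated MnO2 (excess), CH2Cl2, rt
Reagents that add atoms: none
Why: Chemoselective MnO2 oxidation of the secondary allylic alcohol (the tertiary alcohol cannot oxidise); the original stereocentre is erased and its chirality is retained in the quaternary carbinol.

**Step 5**
Reactants: 6
Product: 7, (S)-4-[(Z)-oct-2-en-1-yl]-4-[(trimethylsilyl)oxy]cyclopent-2-en-1-one
Conditions: TMSCl, imidazole, DMF, 0 °C → rt
Reagents that add atoms: chlorotrimethylsilane, C[Si](C)(C)Cl
Why: Silylation of the tertiary alcohol prevents iodoetherification onto the homoallylic Z-olefin in step 6 and alkoxide retro-aldol chemistry in step 9.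

**Step 6**
Reactants: 7
Product: 8, (S)-2-iodo-4-[(Z)-oct-2-en-1-yl]-4-[(trimethylsilyl)oxy]cyclopent-2-en-1-one
Conditions: I2 (2 equiv), pyridine/CH2Cl2 (1:1), 0 °C → rt, dark; aq. Na2S2O3
Reagents that add atoms: iodine, II
Why: Johnson α-iodination of an enone (pyridine conjugate addition, iodination of the enolate, E1cB loss of pyridine); the isolated Z-olefin only complexes iodine reversibly.

**Step 7**
Reactants: 9, methyl hex-5-enoate; 10, (Z)-but-2-ene-1,4-diol (3 equiv)
Product: 11, methyl (Z)-7-hydroxyhept-5-enoate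
Conditions: stereoretentive Ru catechodithiolate metathesis catalyst (5 mol %), THF, 22 °C
Reagents that add atoms: (Z)-but-2-ene-1,4-diol (compound 10), OC/C=C\CO
Why: Z-selective (stereoretentive) olefin cross-metathesis transfers the Z-configured =CH–CH2OH unit to the terminal olefin; the ester and free alcohol are tolerated.

**Step 8**
Reactants: 11
Product: 12, methyl (Z)-7-oxohept-5-enoate
Conditions: Dess–Martin periodinane, NaHCO3, CH2Cl2, 0 °C; quick filtration, used immediately
Reagents that add atoms: none
Why: Buffered Dess–Martin oxidation of the allylic alcohol gives the Z-enal without the acid or base that would isomerise it to E.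

**Step 9**
Reactants: 8; 12 (1.3 equiv)
Product: 13, methyl (5Z,7S)-7-hydroxy-7-[(1R,5S)-3-iodo-5-[(Z)-oct-2-en-1-yl]-2-oxo-5-[(trimethylsilyl)oxy]cyclopent-3-en-1-yl]hept-5-enoate
Conditions: LDA (1.1 equiv), THF, −78 °C, 30 min; then 12, −78 °C, 15 min; AcOH/THF quench at −78 °C; chromatography to remove the minor 7-epimer
Reagents that add atoms: none beyond aldehyde 12, COC(=O)CCC/C=C\C=O
Why: Kinetic directed lithium aldol at the only enolisable position (C8). The ring-locked (E)-enolate reacts through a Zimmerman–Traxler chair to give the 7,8-anti relationship (7S). The aldehyde approaches the face anti to the octenyl chain and syn to the smaller O-substituent, setting 8R, which is also the thermodynamically preferred trans arrangement of the two carbon chains.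

**Step 10**
Reactants: 13
Product: 14, methyl (5Z,7S)-7-acetoxy-7-[(1R,5S)-3-iodo-5-[(Z)-oct-2-en-1-yl]-2-oxo-5-[(trimethylsilyl)oxy]cyclopent-3-en-1-yl]hept-5-enoate
Conditions: Ac2O, pyridine, CH2Cl2, 0 °C, no DMAP, short reaction time
Reagents that add atoms: acetic anhydride, CC(=O)OC(C)=O
Why: O-acetylation of the secondary allylic alcohol with retention at C7; cold, DMAP-free conditions avoid E1cB loss of the β-acetoxy group to the cross-conjugated dienone.

**Step 11**
Reactants: 14
Product: 15, 7-acetoxy-7,8-dihydroiodovulone I, methyl (5Z,7S)-7-acetoxy-7-[(1R,5S)-5-hydroxy-3-iodo-5-[(Z)-oct-2-en-1-yl]-2-oxocyclopent-3-en-1-yl]hept-5-enoate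
Conditions: AcOH/THF/H2O (3:1:1), rt
Reagents that add atoms: none
Why: Mild acidic hydrolysis of the tertiary TMS ether; base-free conditions leave the β-acetoxy ketone, methyl ester, vinyl iodide and both Z-olefins untouched.

**Compound list**
1 | (R)-4-[(tert-butyldimethylsilyl)oxy]cyclopent-2-en-1-one | O=C1C=C[C@H](O[Si](C)(C)C(C)(C)C)C1 | starting material
2 | 1-bromooct-2-yne | CCCCCC#CCBr | starting material
3 | (1S,4R)-4-(TBSO)-1-(oct-2-yn-1-yl)cyclopent-2-en-1-ol | CCCCCC#CC[C@@]1(O)C=C[C@H](O[Si](C)(C)C(C)(C)C)C1 | intermediate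
4 | (1S,4R)-4-(TBSO)-1-[(Z)-oct-2-en-1-yl]cyclopent-2-en-1-ol | CCCCC/C=C\C[C@@]1(O)C=C[C@H](O[Si](C)(C)C(C)(C)C)C1 | intermediate
5 | (1S,4R)-1-[(Z)-oct-2-en-1-yl]cyclopent-2-ene-1,4-diol | CCCCC/C=C\C[C@@]1(O)C=C[C@H](O)C1 | intermediate
6 | (S)-4-hydroxy-4-[(Z)-oct-2-en-1-yl]cyclopent-2-en-1-one | CCCCC/C=C\C[C@@]1(O)C=CC(=O)C1 | intermediate
7 | (S)-4-[(Z)-oct-2-en-1-yl]-4-[(trimethylsilyl)oxy]cyclopent-2-en-1-one | CCCCC/C=C\C[C@@]1(O[Si](C)(C)C)C=CC(=O)C1 | intermediate
8 | (S)-2-iodo-4-[(Z)-oct-2-en-1-yl]-4-[(trimethylsilyl)oxy]cyclopent-2-en-1-one | CCCCC/C=C\C[C@@]1(O[Si](C)(C)C)C=C(I)C(=O)C1 | intermediate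
9 | methyl hex-5-enoate | COC(=O)CCCC=C | starting material
10 | (Z)-but-2-ene-1,4-diol | OC/C=C\CO | starting material
11 | methyl (Z)-7-hydroxyhept-5-enoate | COC(=O)CCC/C=C\CO | intermediate
12 | methyl (Z)-7-oxohept-5-enoate | COC(=O)CCC/C=C\C=O | intermediate
13 | (7S,8R,12S) aldol adduct, 12-O-TMS, 7-OH | CCCCC/C=C\C[C@@]1(O[Si](C)(C)C)C=C(I)C(=O)[C@@H]1[C@H](/C=C\CCCC(=O)OC)O | intermediate
14 | (7S,8R,12S) 7-acetate, 12-O-TMS | CCCCC/C=C\C[C@@]1(O[Si](C)(C)C)C=C(I)C(=O)[C@@H]1[C@H](/C=C\CCCC(=O)OC)OC(C)=O | intermediate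
15 | 7-acetoxy-7,8-dihydroiodovulone I | CCCCC/C=C\C[C@@]1(O)C=C(I)C(=O)[C@@H]1[C@H](/C=C\CCCC(=O)OC)OC(C)=O | target

**Step count**
Total steps: 11. Longest linear sequence: 9 (steps 1–6, then 9–11); the enal branch is 2 steps (7–8).

**Three steps most likely to fail**
1. Step 9 (aldol). Lithium aldols of cyclic enolates often give only modest anti/syn ratios at C7, the 2-iodoenone enolate may be fragile, and the Z-enal can isomerise. Fallback: run the aldol on the non-iodinated enone 7 with the non-isomerisable ynal methyl 7-oxohept-5-ynoate, Lindlar-reduce, and iodinate (I2/pyridine) at the free-aldol stage before acetylation. Any 7-epimer is converted by Mitsunobu inversion with AcOH, which installs the acetate directly.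
2. Step 1 (propargylation). The allenyl carbinol regioisomer or poor facial selectivity could compete. Fallback: add the lithium enolate of tert-butyl acetate to 1 (anti to OTBS), reduce the ester to the aldehyde with DIBAL-H, and build the Z-olefin by salt-free Wittig reaction with hexylidenetriphenylphosphorane. This replaces steps 1–2.
3. Step 10 (acetylation). The β-acetoxy ketone can undergo E1cB elimination to the iodovulone-type dienone or epimerise at C8. Fallback: trap the lithium aldolate of step 9 in situ with Ac2O at −78 °C (one-pot aldol–acylation, no amine base, no isolated β-hydroxy ketone), or use neutral enzymatic acetylation (lipase, vinyl acetate).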